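The bonds C4–C5, C9–C10 and C8–O of the ent-labdane core are cut together. The feature used is that ring A with its quaternary C4 (equatorial C18 oxygen, axial methyl), the trans C5–C10 junction of rings A and B, C9 and the tertiary C8 oxygen all lie along one (E,E)-farnesylacetic acid chain, whose C13 carboxyl sits within bonding distance of C8. One Lewis-acid cascade from an enantiopure C3–C4 epoxide closes ring A, ring B and a temporary C8–O–C13 δ-lactone and fixes C4, C5, C8, C9 and C10. Its precursor is the open-chain (3R,4R)-epoxy acid with a silyl-protected C18 oxygen. The C13 methyl centre and the angelate follow afterwards.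

Key step: step 6

Assumption: (2E,6E)-farnesyl bromide is bought geometrically pure; labdane numbering is used from compound 4 on (C13 = carboxyl carbon of the chain, C18 = oxygenated carbon on C4).

Remark: the cascade closes three rings (ring A, ring B and the δ-lactone), the oxygen closure at C8 is of the 6-endo kind, and the 3R,4R epoxide requires the D-(−)-tartrate.

Step 1
Reactants: 1 (2E,6E)-farnesyl bromide; 2 methyl acetate
Product: 4 methyl (4E,8E)-5,9,13-trimethyltetradeca-4,8,12-trienoate (methyl farnesylacetate), via lithium enolate 3 (not isolated)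
Conditions: LiN(iPr)2 (1.3 equiv), 2 (1.4 equiv), THF, −78 °C; then 1, DMPU, −78 → −20 °C
Reagents that add atoms: none
Why: Enolate alkylation (SN2) of an ester lithium enolate by a primary allylic bromide is a standard C–C bond formation that takes place at the CH2Br carbon and leaves both (E)-alkenes of the farnesyl unit untouched.

Step 2
Reactants: 4 methyl farnesylacetate
Product: 5 methyl (4E,8E,12E)-14-hydroxy-5,9,13-trimethyltetradeca-4,8,12-trienoate
Conditions: SeO2 (0.3 equiv), t-BuOOH (3 equiv), salicylic acid (0.1 equiv), CH2Cl2, 0 °C → rt, stopped at partial conversion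
Reagents that add atoms: tert-butyl hydroperoxide, CC(C)(C)OO (net source of the new oxygen; SeO2 is the catalytic carrier)
Why: Catalytic SeO2 allylic oxidation (ene reaction followed by [2,3]-sigmatropic shift) prefers the most exposed terminal trisubstituted alkene and hydroxylates the methyl group trans to the chain, so the (12E)-allylic alcohol should result, and stopping early spares the two internal alkenes.

Step 3
Reactants: 5 the (12E)-allylic alcohol
Product: 6 methyl (4E,8E)-11-[(2R,3R)-3-(hydroxymethyl)-3-methyloxiran-2-yl]-5,9-dimethylundeca-4,8-dienoate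
Conditions: Ti(OiPr)4 (0.1 equiv), D-(−)-diethyl tartrate (0.12 equiv), t-BuOOH (2 equiv), 4 Å molecular sieves, CH2Cl2, −20 °C
Reagents that add atoms: tert-butyl hydroperoxide, CC(C)(C)OO
Why: Sharpless asymmetric epoxidation acts only on the allylic alcohol, and the D-(−)-tartrate titanium complex delivers oxygen to the alkene face that gives the (2R,3R)-epoxy alcohol (C3 R and C4 R in labdane numbering), the mirror image of what L-(+)-tartrate gives with (E)-allylic alcohols.

Step 4
Reactants: 6 the (2R,3R)-epoxy alcohol
Product: 7 methyl (4E,8E)-11-[(2R,3R)-3-{[tert-butyl(diphenyl)silyl]oxymethyl}-3-methyloxiran-2-yl]-5,9-dimethylundeca-4,8-dienoate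
Conditions: t-BuPh2SiCl (1.2 equiv), imidazole (2 equiv), CH2Cl2, 0 °C → rt
Reagents that add atoms: tert-butyldiphenylsilyl chloride, CC(C)(C)[Si](Cl)(c1ccccc1)c1ccccc1
Why: Silylation of the primary alcohol under imidazole catalysis does not touch the epoxide, and the bulky, weakly basic silyl ether is chosen so that O18 neither binds the Lewis acid strongly nor attacks a cation in step 6.

Step 5
Reactants: 7 the silyl-protected epoxy ester
Product: 8 (4E,8E)-11-[(2R,3R)-3-{[tert-butyl(diphenyl)silyl]oxymethyl}-3-methyloxiran-2-yl]-5,9-dimethylundeca-4,8-dienoic acid (3,4-epoxy-18-silyloxy-(E,E)-farnesylacetic acid)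
Conditions: LiOH·H2O (3 equiv), THF/MeOH/H2O 3:1:1, rt; then aq. KHSO4 to pH 4 at 0 °C, used at once
Reagents that add atoms: lithium hydroxide, [Li+].[OH-] (its oxygen becomes the carboxyl OH)
Why: Saponification of an unhindered methyl ester by hydroxide proceeds at room temperature, where neither the hindered trisubstituted epoxide nor the silyl ether reacts, and the cold, mildly acidic work-up avoids acid-induced epoxide opening.

Step 6
Reactants: 8 the (3R,4R)-epoxy acid
Product: 10 (3R,4S,5S,8S,9S,10R)-18-(tert-butyldiphenylsilyloxy)-3-hydroxy-14,15,16-trinorlabdan-13,8-olide (trans-decalin δ-lactone of the ent series; 3-OH and C18 equatorial), via dichloroaluminium carboxylate 9 (not isolated)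
Conditions: MeAlCl2 (1.05 equiv), CH2Cl2 (0.01 M), −78 °C, 10 min; then MeAlCl2 (1.5 equiv), −78 → −50 °C; Et3N/MeOH, then aq. potassium sodium tartrate
Reagents that add atoms: none
Why: The first equivalent of MeAlCl2 turns the acid into its aluminium carboxylate 9 with loss of methane, so no free proton is present, and the excess binds the epoxide oxygen; the tertiary C4–O bond then ionises under backside attack of C5=C10, the C10 cation is taken by C8=C9 and the C8 cation by the carboxylate oxygen, the AlCl2 group ending on the C3 alkoxide. The closest known reaction type is the Lewis-acid epoxy-polyene cyclisation with internal oxygen termination, as in the acid-induced cyclisation of farnesylacetic and homofarnesic acids to lactones. Three rings close: ring A by 6-endo attack of C5 on C4 (both epoxide carbons end in the ring), ring B by 6-endo attack of C9 on C10, and the δ-lactone by 6-endo capture at C8 of the former C8=C9 bond. C3 keeps the configuration set in step 3, C4 is inverted so that the (E)-CH2OSi arm becomes equatorial and the methyl axial, C5 and C10 follow from anti addition across the (E)-C5=C10 bond in a chair (trans fusion), and C9 and C8 from anti addition across the (E)-C8=C9 bond in a second chair (H9 axial, O8 equatorial, C17 axial), the 3R epoxide fixing the ent absolute sense. The step needs opening at C4 and not at C3, complete bicyclisation, and oxygen capture in place of proton loss: the tertiary C4, the proton-scavenging Al–Me bond, high dilution at low temperature, the weakly basic silyl ether and a carboxylate held three carbons from C9 secure this, and the slower ionisation caused by the CH2OSi group is met by excess Lewis acid and slow warming.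

Step 7
Reactants: 10 the 3-hydroxy lactone
Product: 11 the O-(imidazol-1-ylthiocarbonyl) derivative of 10 at C3
Conditions: 1,1'-thiocarbonyldiimidazole (3 equiv), DMAP (0.3 equiv), toluene, 100 °C
Reagents that add atoms: 1,1'-thiocarbonyldiimidazole, S=C(n1ccnc1)n1ccnc1
Why: Thioacylation of the equatorial secondary C3 alcohol (first half of the Barton–McCombie deoxygenation) needs no strong base, so the lactone and the silyl ether stay intact and no stereocentre is touched.

Step 8
Reactants: 11 the C3 thiocarbonylimidazolide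
Product: 12 (4S,5S,8S,9S,10R)-18-(tert-butyldiphenylsilyloxy)-14,15,16-trinorlabdan-13,8-olide
Conditions: Bu3SnH (2 equiv), AIBN (0.2 equiv), toluene, 110 °C
Reagents that add atoms: none
Why: In the Barton–McCombie radical deoxygenation the stannyl radical adds to C=S, the C3–O bond fragments to a secondary radical with no β-leaving group, and hydrogen transfer from Bu3SnH gives the C3 methylene, which removes the C3 stereocentre without affecting the others.

Step 9
Reactants: 12 the deoxygenated δ-lactone
Product: 14 (4S,5S,8S,9S,10R)-18-(tert-butyldiphenylsilyloxy)-8-hydroxy-14,15-dinorlabdan-13-one, via lithium hemiketalate 13 (not isolated)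
Conditions: MeLi (1.3 equiv), THF, −78 °C; sat. aq. NH4Cl at −78 °C
Reagents that add atoms: methyllithium, [Li]C
Why: Addition of MeLi to the lactone carbonyl C13 stops at the cyclic lithium hemiketalate at −78 °C, which only on protonation opens to the C13 methyl ketone (C16 installed) and the free C8 tertiary alcohol, a known way from lactones to methyl ketones without double addition.

Step 10
Reactants: 14 the 8-hydroxy-13-ketone
Product: 15 methyl (13E)-(4S,5S,8S,9S,10R)-18-(tert-butyldiphenylsilyloxy)-8-hydroxylabd-13-en-15-oate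
Conditions: (MeO)2P(O)CH2CO2Me (5 equiv), NaH (5 equiv), THF, 0 → 65 °C; chromatography to remove the minor (13Z) isomer
Reagents that add atoms: trimethyl phosphonoacetate, COC(=O)CP(=O)(OC)OC
Why: Horner–Wadsworth–Emmons olefination of the methyl ketone with a stabilised phosphonate anion favours, through reversible addition, the (13E)-enoate with the ester trans to the larger C12 chain, while the excess anion covers the C8 alkoxide and the minor (13Z) isomer, which would lead to the 13-epimer, is separated.

Step 11
Reactants: 15 the (13E)-enoate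
Product: 16 (13E)-(4S,5S,8S,9S,10R)-18-(tert-butyldiphenylsilyloxy)labd-13-ene-8,15-diol
Conditions: iBu2AlH (4 equiv), CH2Cl2, −78 → 0 °C; aq. potassium sodium tartrate
Reagents that add atoms: none
Why: 1,2-Reduction of the conjugated ester by iBu2AlH gives the allylic alcohol without changing the alkene geometry, and it provides the hydroxyl that directs the hydrogenation in step 12.

Step 12
Reactants: 16 the (13E)-allylic alcohol
Product: 17 (4S,5S,8S,9S,10R,13S)-18-(tert-butyldiphenylsilyloxy)labdane-8,15-diol
Conditions: H2 (100 atm), Ru(OAc)2[(R)-BINAP] (1 mol %), 95% aq. MeOH, 20 °C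
Reagents that add atoms: none
Why: In the Noyori asymmetric hydrogenation the allylic hydroxyl binds divalent ruthenium and directs hydride delivery to one alkene face: as geraniol gives (S)-citronellol with the (R)-BINAP complex, the (13E)-alcohol should give the 13S centre, while the remote C8 hydroxyl and the silyl ether take no part and high pressure suppresses alkene migration.

Step 13
Reactants: 17 the 8,15-diol
Product: 18 (4S,5S,8S,9S,10R,13S)-18-(tert-butyldiphenylsilyloxy)-8-hydroxylabdan-15-oic acid
Conditions: TEMPO (0.2 equiv), PhI(OAc)2 (2.5 equiv), MeCN/H2O 1:1, rt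
Reagents that add atoms: water, O (second oxygen of the carboxyl group)
Why: The oxoammonium (TEMPO) oxidation in aqueous acetonitrile takes the primary alcohol through the aldehyde hydrate to the acid, cannot oxidise the tertiary C8 alcohol, and does not endanger C13, which is β to the new carbonyl.

Step 14
Reactants: 18 the 15-oic acid
Product: 19 allyl (4S,5S,8S,9S,10R,13S)-18-(tert-butyldiphenylsilyloxy)-8-hydroxylabdan-15-oate
Conditions: allyl bromide (1.5 equiv), K2CO3 (2 equiv), DMF, rt
Reagents that add atoms: allyl bromide, C=CCBr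
Why: O-Alkylation of the carboxylate (SN2) leaves the tertiary alcohol untouched under carbonate base, and the allyl ester is chosen because it can be removed at the end under neutral conditions that an angelate survives.

Step 15
Reactants: 19 the allyl ester silyl ether
Product: 20 allyl (4S,5S,8S,9S,10R,13S)-8,18-dihydroxylabdan-15-oate
Conditions: Bu4NF (3 equiv), AcOH (3 equiv), THF, rt → 40 °C
Reagents that add atoms: none
Why: Fluoride-induced cleavage of the Si–O bond frees the primary C18 alcohol, and buffering with acetic acid keeps the medium from hydrolysing the allyl ester.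

Step 16
Reactants: 20 the 8,18-diol allyl ester; 21 angelic acid [(Z)-2-methylbut-2-enoic acid]
Product: 23 allyl (4S,5S,8S,9S,10R,13S)-8-hydroxy-18-[(Z)-2-methylbut-2-enoyloxy]labdan-15-oate, via mixed anhydride 22 (not isolated)
Conditions: 21 (3 equiv), 2,4,6-trichlorobenzoyl chloride (3 equiv), Et3N (3 equiv), toluene, rt, 2 h; then 20, toluene, 80 °C, no DMAP
Reagents that add atoms: none
Why: In the Yamaguchi esterification the preformed mixed anhydride transfers the angeloyl group to the primary C18 alcohol on heating, and without a nucleophilic catalyst the (Z)-geometry should be kept (such catalysts cause isomerisation to the tiglate), while the tertiary C8 alcohol is too hindered to be acylated.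

Step 17
Reactants: 23 the angelate allyl ester
Product: 24 (4S,5S,8S,9S,10R,13S)-8-hydroxy-18-[(Z)-2-methylbut-2-enoyloxy]labdan-15-oic acid (target)
Conditions: Pd(PPh3)4 (5 mol %), morpholine (5 equiv), THF, rt; mild acidic work-up
Reagents that add atoms: none
Why: In the Tsuji–Trost deallylation zerovalent palladium ionises only the allyl ester to a π-allyl complex that morpholine captures, so the acid is freed under neutral conditions at room temperature without touching the angelate or the tertiary alcohol.

Compound list
1 | (2E,6E)-farnesyl bromide | CC(C)=CCC/C(C)=C/CC/C(C)=C/CBr | starting material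
2 | methyl acetate | COC(C)=O | starting material
3 | lithium enolate of methyl acetate | [Li+].[O-]C(=C)OC | intermediate
4 | methyl (4E,8E)-5,9,13-trimethyltetradeca-4,8,12-trienoate | COC(=O)CC/C=C(C)/CC/C=C(C)/CCC=C(C)C | intermediate
5 | methyl (4E,8E,12E)-14-hydroxy-5,9,13-trimethyltetradeca-4,8,12-trienoate | COC(=O)CC/C=C(C)/CC/C=C(C)/CC/C=C(C)/CO | intermediate
6 | methyl (4E,8E)-11-[(2R,3R)-3-(hydroxymethyl)-3-methyloxiran-2-yl]-5,9-dimethylundeca-4,8-dienoate | COC(=O)CC/C=C(C)/CC/C=C(C)/CC[C@H]1O[C@]1(C)CO | intermediate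
7 | tert-butyldiphenylsilyl ether of 6 | COC(=O)CC/C=C(C)/CC/C=C(C)/CC[C@H]1O[C@]1(C)CO[Si](c2ccccc2)(c2ccccc2)C(C)(C)C | intermediate
8 | (3R,4R)-3,4-epoxy-18-(tert-butyldiphenylsilyloxy)-(E,E)-farnesylacetic acid | OC(=O)CC/C=C(C)/CC/C=C(C)/CC[C@H]1O[C@]1(C)CO[Si](c2ccccc2)(c2ccccc2)C(C)(C)C | intermediate
9 | dichloroaluminium carboxylate of 8 | Cl[Al](Cl)OC(=O)CC/C=C(C)/CC/C=C(C)/CC[C@H]1O[C@]1(C)CO[Si](c2ccccc2)(c2ccccc2)C(C)(C)C | intermediate
10 | (3R,4S,5S,8S,9S,10R)-18-(tert-butyldiphenylsilyloxy)-3-hydroxy-14,15,16-trinorlabdan-13,8-olide | CC(C)(C)[Si](c1ccccc1)(c1ccccc1)OC[C@@]1(C)[C@H](O)CC[C@]2(C)[C@@H]1CC[C@]3(C)OC(=O)CC[C@@H]23 | intermediate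
11 | C3 O-(imidazol-1-ylthiocarbonyl) derivative of 10 | CC(C)(C)[Si](c1ccccc1)(c1ccccc1)OC[C@@]1(C)[C@H](OC(=S)n4ccnc4)CC[C@]2(C)[C@@H]1CC[C@]3(C)OC(=O)CC[C@@H]23 | intermediate
12 | (4S,5S,8S,9S,10R)-18-(tert-butyldiphenylsilyloxy)-14,15,16-trinorlabdan-13,8-olide | CC(C)(C)[Si](c1ccccc1)(c1ccccc1)OC[C@@]1(C)CCC[C@]2(C)[C@@H]1CC[C@]3(C)OC(=O)CC[C@@H]23 | intermediate
13 | lithium hemiketalate from 12 and MeLi (C13 configuration not defined) | CC(C)(C)[Si](c1ccccc1)(c1ccccc1)OC[C@@]1(C)CCC[C@]2(C)[C@@H]1CC[C@]3(C)OC(C)([O-])CC[C@@H]23.[Li+] | intermediate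
14 | (4S,5S,8S,9S,10R)-18-(tert-butyldiphenylsilyloxy)-8-hydroxy-14,15-dinorlabdan-13-one | CC(C)(C)[Si](c1ccccc1)(c1ccccc1)OC[C@@]1(C)CCC[C@]2(C)[C@@H]1CC[C@](C)(O)[C@H]2CCC(C)=O | intermediate
15 | methyl (13E)-18-(tert-butyldiphenylsilyloxy)-8-hydroxylabd-13-en-15-oate (ent series) | CC(C)(C)[Si](c1ccccc1)(c1ccccc1)OC[C@@]1(C)CCC[C@]2(C)[C@@H]1CC[C@](C)(O)[C@H]2CC/C(C)=C/C(=O)OC | intermediate
16 | (13E)-18-(tert-butyldiphenylsilyloxy)labd-13-ene-8,15-diol (ent series) | CC(C)(C)[Si](c1ccccc1)(c1ccccc1)OC[C@@]1(C)CCC[C@]2(C)[C@@H]1CC[C@](C)(O)[C@H]2CC/C(C)=C/CO | intermediate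
17 | (13S)-18-(tert-butyldiphenylsilyloxy)labdane-8,15-diol (ent series) | CC(C)(C)[Si](c1ccccc1)(c1ccccc1)OC[C@@]1(C)CCC[C@]2(C)[C@@H]1CC[C@](C)(O)[C@H]2CC[C@H](C)CCO | intermediate
18 | (13S)-18-(tert-butyldiphenylsilyloxy)-8-hydroxylabdan-15-oic acid (ent series) | CC(C)(C)[Si](c1ccccc1)(c1ccccc1)OC[C@@]1(C)CCC[C@]2(C)[C@@H]1CC[C@](C)(O)[C@H]2CC[C@H](C)CC(=O)O | intermediate
19 | allyl ester of 18 | CC(C)(C)[Si](c1ccccc1)(c1ccccc1)OC[C@@]1(C)CCC[C@]2(C)[C@@H]1CC[C@](C)(O)[C@H]2CC[C@H](C)CC(=O)OCC=C | intermediate
20 | allyl (13S)-8,18-dihydroxylabdan-15-oate (ent series) | OC[C@@]1(C)CCC[C@]2(C)[C@@H]1CC[C@](C)(O)[C@H]2CC[C@H](C)CC(=O)OCC=C | intermediate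
21 | angelic acid | C/C=C(/C)C(=O)O | starting material
22 | angelic 2,4,6-trichlorobenzoic mixed anhydride | C/C=C(/C)C(=O)OC(=O)c1c(Cl)cc(Cl)cc1Cl | intermediate
23 | allyl (13S)-18-angeloyloxy-8-hydroxylabdan-15-oate (ent series) | C/C=C(/C)C(=O)OC[C@@]1(C)CCC[C@]2(C)[C@@H]1CC[C@](C)(O)[C@H]2CC[C@H](C)CC(=O)OCC=C | intermediate
24 | (4S,5S,8S,9S,10R,13S)-18-angeloyloxy-8-hydroxylabdan-15-oic acid | C/C=C(/C)C(=O)OC[C@@]1(C)CCC[C@]2(C)[C@@H]1CC[C@](C)(O)[C@H]2CC[C@H](C)CC(=O)O | target

Total step count: 17
Longest linear sequence: 17 steps (1 to 24); angelic acid 21 enters in step 16.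

Steps most likely to fail

Step 6. The electron-withdrawing CH2OSi group slows ionisation of the C4–O bond, so a 1,2-hydride shift of the activated epoxide, a stop after ring A, or proton loss from the C8 cation may compete with lactone capture. The fallback sets out from 7 and replaces the cationic cascade by a radical one, adding the C8 oxygen afterwards. Cp2TiCl (trivalent titanium, made from Cp2TiCl2 and Mn dust, THF, rt) opens the epoxide homolytically at C4, which the CH2OSi group does not retard. The 6-endo/6-endo radical cascade should end by hydrogen loss to methyl 18-(tert-butyldiphenylsilyloxy)-3-hydroxy-14,15,16-trinorlabd-8(17)-en-13-oate F1. The larger CH2OSi group is expected to take the equatorial site at C4, and a C4 epimer would be separated at this stage. Mukaiyama hydration (Mn(dpm)3, PhSiH3, O2, i-PrOH) should bring oxygen to C8 from the face opposite the axial C10 methyl and give methyl 18-(tert-butyldiphenylsilyloxy)-3,8-dihydroxy-14,15,16-trinorlabdan-13-oate F2. Warming F2 with pyridinium p-toluenesulfonate in toluene lactonises it with loss of methanol, and the route is rejoined at 10.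

Step 2. Oxidation may spread over the three trisubstituted alkenes and run on to the enal. The fallback sets out from 4 and builds the (E)-allylic alcohol by cleavage and olefination. NBS in aqueous THF at 0 °C adds to the terminal alkene and gives methyl (4E,8E)-12-bromo-13-hydroxy-5,9,13-trimethyltetradeca-4,8-dienoate F3. K2CO3 in MeOH closes it to racemic methyl (4E,8E)-11-(3,3-dimethyloxiran-2-yl)-5,9-dimethylundeca-4,8-dienoate F4. HIO4 in aqueous THF cleaves this to methyl (4E,8E)-5,9-dimethyl-12-oxododeca-4,8-dienoate F5 and acetone. A Wittig reaction with the stabilised ylide Ph3P=C(CH3)CHO in hot toluene gives methyl (4E,8E,12E)-5,9,13-trimethyl-14-oxotetradeca-4,8,12-trienoate F6. NaBH4 in MeOH at 0 °C reduces only the aldehyde, and the route is rejoined at 5.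

Step 10. Olefination of a methyl ketone gives incomplete (E)-selectivity, and reversible hemiketal formation with the C8 alkoxide may lower the reactivity of the ketone; any (13Z) material carried on would end as the 13-epimer. The fallback sets out from 12 and fixes the alkene geometry by syn carbometalation. iBu2AlH (1.1 equiv, CH2Cl2, −78 °C) reduces the lactone to the cyclic hemiacetal 18-(tert-butyldiphenylsilyloxy)-14,15,16-trinorlabdane-8,13-lactol F7. The Ohira–Bestmann reagent (dimethyl 1-diazo-2-oxopropylphosphonate, K2CO3, MeOH) converts it to 18-(tert-butyldiphenylsilyloxy)-15,16-dinorlabd-13-yn-8-ol F8. Negishi carboalumination (Me3Al, Cp2ZrCl2, CH2Cl2; then paraformaldehyde) adds methyl and aluminium to the same side of the alkyne and so gives only the (13E)-allylic alcohol. The route is rejoined at 16, and steps 9 to 11 are bypassed.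

Further compounds
F1 | step 6 | methyl 18-(tert-butyldiphenylsilyloxy)-3-hydroxy-14,15,16-trinorlabd-8(17)-en-13-oate (ent series) | CC(C)(C)[Si](c1ccccc1)(c1ccccc1)OC[C@@]1(C)[C@H](O)CC[C@]2(C)[C@@H]1CCC(=C)[C@H]2CCC(=O)OC
F2 | step 6 | methyl 18-(tert-butyldiphenylsilyloxy)-3,8-dihydroxy-14,15,16-trinorlabdan-13-oate (ent series) | CC(C)(C)[Si](c1ccccc1)(c1ccccc1)OC[C@@]1(C)[C@H](O)CC[C@]2(C)[C@@H]1CC[C@](C)(O)[C@H]2CCC(=O)OC
F3 | step 2 | methyl (4E,8E)-12-bromo-13-hydroxy-5,9,13-trimethyltetradeca-4,8-dienoate (racemic) | COC(=O)CC/C=C(C)/CC/C=C(C)/CCC(Br)C(C)(C)O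
F4 | step 2 | methyl (4E,8E)-11-(3,3-dimethyloxiran-2-yl)-5,9-dimethylundeca-4,8-dienoate (racemic) | COC(=O)CC/C=C(C)/CC/C=C(C)/CCC1OC1(C)C
F5 | step 2 | methyl (4E,8E)-5,9-dimethyl-12-oxododeca-4,8-dienoate | COC(=O)CC/C=C(C)/CC/C=C(C)/CCC=O
F6 | step 2 | methyl (4E,8E,12E)-5,9,13-trimethyl-14-oxotetradeca-4,8,12-trienoate | COC(=O)CC/C=C(C)/CC/C=C(C)/CC/C=C(C)/C=O
F7 | step 10 | 18-(tert-butyldiphenylsilyloxy)-14,15,16-trinorlabdane-8,13-lactol (ent series) | CC(C)(C)[Si](c1ccccc1)(c1ccccc1)OC[C@@]1(C)CCC[C@]2(C)[C@@H]1CC[C@]3(C)OC(O)CC[C@@H]23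
F8 | step 10 | 18-(tert-butyldiphenylsilyloxy)-15,16-dinorlabd-13-yn-8-ol (ent series) | CC(C)(C)[Si](c1ccccc1)(c1ccccc1)OC[C@@]1(C)CCC[C@]2(C)[C@@H]1CC[C@](C)(O)[C@H]2CCC#C
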